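A direct plan would start from ring A: 2-methylphloroglucinol A1 would be formylated and dibenzylated to salicylaldehyde A2, closed to coumarin A3, and a copper-catalysed conjugate addition of an isobutyl Grignard reagent would give dihydrocoumarin A4.
Ring B would then be grown on the lactone enolate of A4 with 2,2,4,4-tetramethylcyclobutane-1,3-dione A5 to give A6; hydrogenolysis to triol A7 and a TiCl4 Friedel–Crafts acylation would finish.
Its weakest steps would be these. (a) The partial benzylation would have to tell apart two hydroxyl groups that are both chelated to the formyl group, so the position of the lactone oxygen would rest on a small rate difference and a crystallisation, and two steps would go into protecting groups alone.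
(b) The ring B construction by enolate addition, retro-Claisen opening and Dieckmann closure would be a cascade without precedent and with several competing exits, run on material whose configuration would come from a conjugate addition of untested facial sense.
(c) The Friedel–Crafts acylation as last step would put a strong Lewis acid on the finished adduct, which could ionise the doubly activated benzylic C–C bond (racemisation), close a phenol onto ring B or acylate on oxygen, all on the most precious material.

Plan of the new route (ring A numbered C1 methyl, C2 OH, C3 acyl, C4 OH, C5 bearing the stereocentre, C6 OH):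
Ring A is built last: it is cut at C2–C3 (Claisen) and unfolded into the 3,5,7-triketo ester PhCH2CH2CO–CH2–CO–CH(R*)–CO–CH(CH3)–CO2CH3, which is stored as a 4-pyranone.
That chain is cut at C4–C5 (γ-acylation by an alkynyl Weinreb amide) and at C6–C1 (Claisen opening of an enol δ-lactone by methyl propanoate); the lactone is cut at the bond from ring B to the stereocentre (iminium-catalysed Michael addition of syncarpic acid to an enal).
Ring order: ring B (bought), then a dihydropyranone fused to ring B that holds the stereocentre, then a 4-pyranone, then ring A.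
Enabling feature: ring A carries oxygen on C2, C4 and C6 and carbon on C1, C3 and C5, with the acyl group on C3, which is the fold of a tetraketide; the methyl group on C1 blocks the aldol closure that competes with the Claisen closure.
No phenol is protected, ring B is never constructed and no arene is acylated. The stereocentre comes from a catalyst class with a tested facial model and sits between anionic sp2 carbons whenever base is present.
Key step: step 7

Assumption: syncarpic acid 4 is bought; it is a catalogue compound.

Step 1
Reactants: 1 3-methylbutanal; 2 (triphenylphosphoranylidene)acetaldehyde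
Product: 3 (2E)-5-methylhex-2-enal
Conditions: 1 (1.5 equiv), toluene, 80 °C; distillation
Reagents that add atoms: none
Why: Wittig olefination with a stabilised formyl ylide should give the E-enal, and the excess of the volatile aldehyde suppresses a second homologation.

Step 2
Reactants: 3 (2E)-5-methylhex-2-enal; 4 syncarpic acid
Product: 6 (4S)-2-hydroxy-6,6,8,8-tetramethyl-4-(2-methylpropyl)-3,4-dihydro-2H-chromene-5,7(6H,8H)-dione, via open-chain aldehyde 5 (not isolated)
Conditions: (R)-2-[diphenyl(trimethylsilyloxy)methyl]pyrrolidine (15 mol %), CH2Cl2, 0 °C → rt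
Reagents that add atoms: none
Why: Iminium-catalysed Michael addition of a cyclic 1,3-dione to an enal followed by hemiacetalisation: C2 of 4 attacks C3 of the E,s-trans iminium ion on the face away from the C(Ph)2OSiMe3 group, which the steric model for this catalyst class assigns for the R catalyst to the 4S centre, and the enol hydroxyl group then closes onto the aldehyde.

Step 3
Reactants: 6 (4S)-2-hydroxy-6,6,8,8-tetramethyl-4-(2-methylpropyl)-3,4-dihydro-2H-chromene-5,7(6H,8H)-dione
Product: 7 (4S)-6,6,8,8-tetramethyl-4-(2-methylpropyl)-3,4-dihydro-2H-chromene-2,5,7(6H,8H)-trione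
Conditions: TEMPO (10 mol %), PhI(OAc)2 (1.3 equiv), CH2Cl2, rt
Reagents that add atoms: none
Why: Oxoammonium oxidation of a lactol to the lactone, in which the stereocentre is β to the new carbonyl group and is not touched; the product is a vinylogous anhydride that masks the ring B enol and activates the carboxyl carbon.

Step 4
Reactants: 7 (4S)-6,6,8,8-tetramethyl-4-(2-methylpropyl)-3,4-dihydro-2H-chromene-2,5,7(6H,8H)-trione; 8 methyl propanoate
Product: 9 methyl (5S)-5-(2-hydroxy-3,3,5,5-tetramethyl-4,6-dioxocyclohex-1-en-1-yl)-2,7-dimethyl-3-oxooctanoate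
Conditions: 8 (2.6 equiv), LiN(i-Pr)2 (2.6 equiv), THF, −78 °C; then 7, −78 → −30 °C; cold 1 M HCl
Reagents that add atoms: none
Why: Crossed Claisen condensation in which the ester enolate is acylated at the enol-lactone carbonyl, the ring B enolate serves as a leaving group that stays in the molecule, and the β-keto ester is shielded as its enolate; the new C2 centre forms as a mixture and is erased when ring A aromatises.

Step 5
Reactants: 10 but-3-yn-1-ylbenzene; 11 N-methoxy-N-methylcarbamoyl chloride
Product: 12 N-methoxy-N-methyl-5-phenylpent-2-ynamide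
Conditions: n-BuLi (1.05 equiv), THF, −78 °C; then 11, −78 → 0 °C
Reagents that add atoms: none
Why: Acylation of a lithium acetylide by a carbamoyl chloride should give the alkynyl Weinreb amide, a non-enolisable donor of the PhCH2CH2C≡C–CO unit.

Step 6
Reactants: 9 methyl (5S)-5-(2-hydroxy-3,3,5,5-tetramethyl-4,6-dioxocyclohex-1-en-1-yl)-2,7-dimethyl-3-oxooctanoate; 12 N-methoxy-N-methyl-5-phenylpent-2-ynamide
Product: 14 methyl 2-{3-[(1S)-1-(2-hydroxy-3,3,5,5-tetramethyl-4,6-dioxocyclohex-1-en-1-yl)-3-methylbutyl]-4-oxo-6-(2-phenylethyl)-4H-pyran-2-yl}propanoate, via ynone 13 (not isolated)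
Conditions: LiN(i-Pr)2 (3.3 equiv), THF, −78 → 0 °C; 12 (1.3 equiv), −78 → −20 °C; cold 1 M HCl; crude 13, Et3N (3 equiv), CH2Cl2, rt
Reagents that add atoms: none
Why: γ-Acylation of a β-keto ester polyanion followed by 6-endo-dig oxa-Michael cycloisomerisation: the amide base removes the enol proton, the C2 proton and then a proton of the only γ position (C4), the C4 carbanion is acylated once because the Weinreb adduct stays chelated until work-up, and in triethylamine the enolate oxygen on C3 of ynone 13 adds to the alkyne to give the 4-pyranone, in which the stereocentre sits on an aromatic carbon.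

Step 7
Reactants: 14 methyl 2-{3-[(1S)-1-(2-hydroxy-3,3,5,5-tetramethyl-4,6-dioxocyclohex-1-en-1-yl)-3-methylbutyl]-4-oxo-6-(2-phenylethyl)-4H-pyran-2-yl}propanoate
Product: 16 3-hydroxy-4,4,6,6-tetramethyl-2-[(1S)-3-methyl-1-[2,4,6-trihydroxy-3-methyl-5-(3-phenylpropanoyl)phenyl]butyl]cyclohex-2-ene-1,5-dione (CNP0188786.1), via triketo ester 15 (not isolated)
Conditions: Mg(OMe)2 (8 equiv), MeOH, H2O (2 equiv), reflux, argon; then 1 M HCl, 0 °C
Reagents that add atoms: water, O
Why: Ring transformation of a 4-pyranone into a benzene ring: hydroxide delivered by Mg(OMe)2 and water adds to C6 of the pyranone (the phenethyl-bearing vinylogous ester carbon; the other α-carbon carries the enolised ester side chain), the ring opens to the magnesium chelate of triketo ester 15, and the carbon between its C5 and C7 ketones attacks the chelated ester carbonyl, expels methoxide and the resulting cyclohexane-1,3,5-trione enolises to ring A. The closest known reaction types are the Mg(OMe)2-induced conversion of pyranone esters into acylphloroglucinols and the Claisen cyclisation of 3,5,7-triketo esters, with base opening of 4-pyranones to 1,3,5-triketones as the first stage. The ring closes in a 6-(enolexo)-exo-trig Claisen mode that forms the C2–C3 bond of ring A; the pyranone oxygen ends as the C6 hydroxyl group and the water oxygen as the side-chain ketone (a methoxide adduct would reach the same ketone in the acidic work-up). No stereocentre is formed, and the existing one stays between the ring B enolate carbon and a chelated enolate, later phenoxide, carbon, so neither neighbour can depart as a stabilised anion and retro-Michael scrambling is shut off until the cold acid quench. The step needs the Claisen closure rather than an aldol aromatisation: the methyl group on C2 of 15 makes the orsellinate-type aldol product quaternary and unable to aromatise, the other aldol would need the unactivated C8 methylene as nucleophile, and magnesium chelation of the β-keto ester is the element known to steer such chains to the Claisen product, while the near-anhydrous medium keeps the ester from being cleaved before it is attacked.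

Compound list
1 | 3-methylbutanal | CC(C)CC=O | starting material
2 | (triphenylphosphoranylidene)acetaldehyde | O=CC=P(c1ccccc1)(c1ccccc1)c1ccccc1 | starting material
3 | (2E)-5-methylhex-2-enal | CC(C)C/C=C/C=O | intermediate
4 | syncarpic acid (3-hydroxy-4,4,6,6-tetramethylcyclohex-2-ene-1,5-dione) | CC1(C)C(=O)C=C(O)C(C)(C)C1=O | starting material
5 | (3S)-3-(2-hydroxy-3,3,5,5-tetramethyl-4,6-dioxocyclohex-1-en-1-yl)-5-methylhexanal | O=CC[C@H](CC(C)C)C1=C(O)C(C)(C)C(=O)C(C)(C)C1=O | intermediate (not isolated)
6 | (4S)-2-hydroxy-6,6,8,8-tetramethyl-4-(2-methylpropyl)-3,4-dihydro-2H-chromene-5,7(6H,8H)-dione (both C2 epimers) | CC(C)C[C@H]1CC(O)OC2=C1C(=O)C(C)(C)C(=O)C2(C)C | intermediate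
7 | (4S)-6,6,8,8-tetramethyl-4-(2-methylpropyl)-3,4-dihydro-2H-chromene-2,5,7(6H,8H)-trione | CC(C)C[C@H]1CC(=O)OC2=C1C(=O)C(C)(C)C(=O)C2(C)C | intermediate
8 | methyl propanoate | CCC(=O)OC | starting material
9 | methyl (5S)-5-(2-hydroxy-3,3,5,5-tetramethyl-4,6-dioxocyclohex-1-en-1-yl)-2,7-dimethyl-3-oxooctanoate (C2 epimers) | COC(=O)C(C)C(=O)C[C@H](CC(C)C)C1=C(O)C(C)(C)C(=O)C(C)(C)C1=O | intermediate
10 | but-3-yn-1-ylbenzene (4-phenylbut-1-yne) | C#CCCc1ccccc1 | starting material
11 | N-methoxy-N-methylcarbamoyl chloride | CON(C)C(=O)Cl | starting material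
12 | N-methoxy-N-methyl-5-phenylpent-2-ynamide | CON(C)C(=O)C#CCCc1ccccc1 | intermediate
13 | methyl 4-[(1S)-1-(2-hydroxy-3,3,5,5-tetramethyl-4,6-dioxocyclohex-1-en-1-yl)-3-methylbutyl]-2-methyl-3,5-dioxo-9-phenylnon-6-ynoate (C2 and C4 not defined) | COC(=O)C(C)C(=O)C(C(=O)C#CCCc1ccccc1)[C@H](CC(C)C)C1=C(O)C(C)(C)C(=O)C(C)(C)C1=O | intermediate (not isolated)
14 | methyl 2-{3-[(1S)-1-(2-hydroxy-3,3,5,5-tetramethyl-4,6-dioxocyclohex-1-en-1-yl)-3-methylbutyl]-4-oxo-6-(2-phenylethyl)-4H-pyran-2-yl}propanoate (epimers at the propanoate carbon) | COC(=O)C(C)C1=C([C@H](CC(C)C)C2=C(O)C(C)(C)C(=O)C(C)(C)C2=O)C(=O)C=C(CCc2ccccc2)O1 | intermediate (key-step precursor)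
15 | methyl 4-[(1S)-1-(2-hydroxy-3,3,5,5-tetramethyl-4,6-dioxocyclohex-1-en-1-yl)-3-methylbutyl]-2-methyl-3,5,7-trioxo-9-phenylnonanoate (formed as its magnesium enolate; C2 and C4 not defined) | COC(=O)C(C)C(=O)C(C(=O)CC(=O)CCc1ccccc1)[C@H](CC(C)C)C1=C(O)C(C)(C)C(=O)C(C)(C)C1=O | intermediate (not isolated)
16 | 3-hydroxy-4,4,6,6-tetramethyl-2-[(1S)-3-methyl-1-[2,4,6-trihydroxy-3-methyl-5-(3-phenylpropanoyl)phenyl]butyl]cyclohex-2-ene-1,5-dione (CNP0188786.1) | Cc1c(O)c(C(=O)CCc2ccccc2)c(O)c([C@H](CC(C)C)C2=C(O)C(C)(C)C(=O)C(C)(C)C2=O)c1O | target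

Total step count: 7. Longest linear sequence: 6 steps (steps 1, 2, 3, 4, 6 and 7).

Steps most likely to fail

Step 7. Opening of the electron-rich, 3-substituted 4-pyranone could be too slow, or the opened chain could re-close through oxygen faster than through carbon; addition of methoxide on the ester-bearing side would lead to an aryl methyl ether. The fallback sets out from 14. Ba(OH)2 in aqueous dioxane at room temperature would open the ring and cleave the ester at the same time to give, as its barium salt, 4-[(1S)-1-(2-hydroxy-3,3,5,5-tetramethyl-4,6-dioxocyclohex-1-en-1-yl)-3-methylbutyl]-2-methyl-3,5,7-trioxo-9-phenylnonanoic acid F1. Acetic anhydride at 0 °C would close the salt to 4-hydroxy-5-[(1S)-1-(2-hydroxy-3,3,5,5-tetramethyl-4,6-dioxocyclohex-1-en-1-yl)-3-methylbutyl]-3-methyl-6-(2-oxo-4-phenylbutyl)-2H-pyran-2-one F2, a 6-(2-oxoalkyl)-4-hydroxy-2-pyranone of the class for which the Mg(OMe)2 rearrangement to acylphloroglucinols is established. Mg(OMe)2 in methanol would open F2 at the lactone carbonyl to 15, and the route is rejoined at 16.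

Step 6. Acylation of the crowded γ-carbanion by the amide could be sluggish, so that conjugate addition to the alkyne or proton return takes over. The fallback sets out from 9. The same polyanion would be added to 5-phenylpent-2-ynal F3 (from 10 with n-BuLi, then DMF), a far stronger electrophile that reacts only at the formyl carbon. This would give the aldol methyl 5-hydroxy-4-[(1S)-1-(2-hydroxy-3,3,5,5-tetramethyl-4,6-dioxocyclohex-1-en-1-yl)-3-methylbutyl]-2-methyl-3-oxo-9-phenylnon-6-ynoate F4. MnO2 in CH2Cl2 would oxidise the propargylic alcohol to ynone 13, which is cyclised with triethylamine to 14, where the route is rejoined.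

Step 2. The strongly acidic, hindered trione could condense at the formyl carbon and close to a 2H-pyran instead of adding in conjugate fashion, or could react through a loose ion pair with poor facial selectivity. The fallback sets out from 3 and 4 and comes back at 7, skipping 6. It uses oxidative N-heterocyclic carbene catalysis: a chiral aminoindanol-derived N-mesityl triazolium salt, a base and 3,3',5,5'-tetra-tert-butyldiphenoquinone in toluene would turn 3 into an α,β-unsaturated acyl azolium ion. Michael addition of 4 and lactonisation would then give 7 directly. No free aldehyde electrophile is present, and no compound outside the list is made.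

Further compounds
F1 | step 7 | 4-[(1S)-1-(2-hydroxy-3,3,5,5-tetramethyl-4,6-dioxocyclohex-1-en-1-yl)-3-methylbutyl]-2-methyl-3,5,7-trioxo-9-phenylnonanoic acid | OC(=O)C(C)C(=O)C(C(=O)CC(=O)CCc1ccccc1)[C@H](CC(C)C)C1=C(O)C(C)(C)C(=O)C(C)(C)C1=O
F2 | step 7 | 4-hydroxy-5-[(1S)-1-(2-hydroxy-3,3,5,5-tetramethyl-4,6-dioxocyclohex-1-en-1-yl)-3-methylbutyl]-3-methyl-6-(2-oxo-4-phenylbutyl)-2H-pyran-2-one | CC1=C(O)C([C@H](CC(C)C)C2=C(O)C(C)(C)C(=O)C(C)(C)C2=O)=C(CC(=O)CCc2ccccc2)OC1=O
F3 | step 6 | 5-phenylpent-2-ynal | O=CC#CCCc1ccccc1
F4 | step 6 | methyl 5-hydroxy-4-[(1S)-1-(2-hydroxy-3,3,5,5-tetramethyl-4,6-dioxocyclohex-1-en-1-yl)-3-methylbutyl]-2-methyl-3-oxo-9-phenylnon-6-ynoate | COC(=O)C(C)C(=O)C(C(O)C#CCCc1ccccc1)[C@H](CC(C)C)C1=C(O)C(C)(C)C(=O)C(C)(C)C1=O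
F0 | step 2 | none | none
A1 | direct plan | 2-methylphloroglucinol | Cc1c(O)cc(O)cc1O
A2 | direct plan | 4,6-bis(benzyloxy)-2-hydroxy-3-methylbenzaldehyde | Cc1c(OCc2ccccc2)cc(OCc2ccccc2)c(C=O)c1O
A3 | direct plan | 5,7-bis(benzyloxy)-8-methyl-2H-chromen-2-one | Cc1c(OCc2ccccc2)cc(OCc2ccccc2)c2c1OC(=O)C=C2
A4 | direct plan | (4R)-5,7-bis(benzyloxy)-8-methyl-4-(2-methylpropyl)-3,4-dihydro-2H-chromen-2-one | Cc1c(OCc2ccccc2)cc(OCc2ccccc2)c2c1OC(=O)C[C@H]2CC(C)C
A5 | direct plan | 2,2,4,4-tetramethylcyclobutane-1,3-dione | CC1(C)C(=O)C(C)(C)C1=O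
A6 | direct plan | 2-[(1S)-1-[4,6-bis(benzyloxy)-2-hydroxy-3-methylphenyl]-3-methylbutyl]-3-hydroxy-4,4,6,6-tetramethylcyclohex-2-ene-1,5-dione | Cc1c(OCc2ccccc2)cc(OCc2ccccc2)c([C@H](CC(C)C)C2=C(O)C(C)(C)C(=O)C(C)(C)C2=O)c1O
A7 | direct plan | 3-hydroxy-4,4,6,6-tetramethyl-2-[(1S)-3-methyl-1-(2,4,6-trihydroxy-3-methylphenyl)butyl]cyclohex-2-ene-1,5-dione | Cc1c(O)cc(O)c([C@H](CC(C)C)C2=C(O)C(C)(C)C(=O)C(C)(C)C2=O)c1O
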